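**Plan**

- Units are numbered 1 to 4 from the top. Unit 4 is the only flavan with a CH2 at C4, has a cis C2-aryl/C3-hydroxyl pair and is bonded through C6, the carbon para to O1. Its ring C (O1, C2, C3, C4, C4a, C8a) is therefore cut at O1–C2 and C3–C4, back to an ortho-quinone methide on a 2,6-dibenzyloxy-4-hydroxyphenyl cap (whose two carbons ortho to the phenol are equivalent) and a (Z)-β-acetoxystyrene.
- The remaining cuts are cap–C4 (unit 3), C4 (unit 2)–C8 (unit 3) and C4 (unit 1)–C6 (unit 2), all leading back to one benzylated 4-alkoxy-(–)-epicatechin.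
- Forward: a unit 1 electrophile brominated at C6 and C8 alkylates C6 of an 8-bromo unit 2 that carries a latent 4-arylthio leaving group. Unit 3 is capped at C4 with silylated 3,5-dibenzyloxyphenol. Silver activation of the thioether then joins the dimer to C8 of the capped unit 3.
- Desilylation and ortho-hydroxymethylation give the salicyl alcohol, the acid-catalysed (4+2) annulation closes ring C of unit 4, and methanolysis followed by hydrogenolysis (benzyl ethers and blocking bromines) ends the route.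
- C2 and C3 of units 1 to 3 come from (–)-epicatechin. The three C4 centres arise by attack trans to the 3-acetoxy group (4β). C2 and C3 of unit 4 come from the Z-alkene (cis) and from the chiral phosphoric acid (absolute sense).

Key step: step 15

Remark: 3,5-dibenzyloxyphenol is taken as a commercial material; the sense of induction of the phosphoric acid in this new pairing cannot be predicted with confidence, so TRIP [3,3'-bis(2,4,6-triisopropylphenyl)-1,1'-binaphthyl-2,2'-diyl hydrogen phosphate] is taken as the enantiomer found to deliver the drawn configuration in a trial on the simple cap alcohol.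

**Route**

Step 1
Reactants: 1 (–)-epicatechin
Product: 2 5,7,3',4'-tetra-O-benzyl-(–)-epicatechin
Conditions: BnBr (4.4 equiv), K2CO3, DMF, 0 °C → rt
Reagents that add atoms: benzyl bromide, BrCc1ccccc1
Why: Williamson etherification under carbonate takes only the four phenols, leaving the secondary 3-hydroxyl free and C2/C3 untouched.

Step 2
Reactants: 2 5,7,3',4'-tetra-O-benzyl-(–)-epicatechin
Product: 3 5,7,3',4'-tetra-O-benzyl-4β-(2-ethoxyethoxy)epicatechin
Conditions: DDQ (2 equiv), EtOCH2CH2OH, CH2Cl2, rt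
Reagents that add atoms: 2-ethoxyethanol, CCOCCO
Why: DDQ benzylic oxidation removes hydride from the C4 methylene activated by the 5,7-dioxygenated ring A, and the alcohol adds to the cation anti to the 3-hydroxyl and 2-aryl groups, which gives the 4β ether.

Step 3
Reactants: 3 5,7,3',4'-tetra-O-benzyl-4β-(2-ethoxyethoxy)epicatechin
Product: 4 3-O-acetyl-5,7,3',4'-tetra-O-benzyl-4β-(2-ethoxyethoxy)epicatechin
Conditions: Ac2O, pyridine, DMAP (cat.), CH2Cl2, rt
Reagents that add atoms: acetic anhydride, CC(=O)OC(C)=O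
Why: DMAP-catalysed acylation caps the only free hydroxyl and provides a participating 3-acetate that later directs nucleophiles to the β-face of C4.

Step 4
Reactants: 4 3-O-acetyl-5,7,3',4'-tetra-O-benzyl-4β-(2-ethoxyethoxy)epicatechin
Product: 5 3-O-acetyl-5,7,3',4'-tetra-O-benzyl-6,8-dibromo-4β-(2-ethoxyethoxy)epicatechin
Conditions: NBS (2.3 equiv), CH2Cl2, –20 °C → rt
Reagents that add atoms: N-bromosuccinimide, O=C1CCC(=O)N1Br
Why: electrophilic aromatic bromination of the phloroglucinol-type ring A at C8 and then C6 leaves the unit 1 electrophile without any nucleophilic ring carbon, so it cannot condense with itself.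

Step 5
Reactants: 4 3-O-acetyl-5,7,3',4'-tetra-O-benzyl-4β-(2-ethoxyethoxy)epicatechin
Product: 6 3-O-acetyl-5,7,3',4'-tetra-O-benzyl-8-bromo-4β-(2-ethoxyethoxy)epicatechin
Conditions: NBS (1.0 equiv), CH2Cl2, –78 → –20 °C
Reagents that add atoms: N-bromosuccinimide, O=C1CCC(=O)N1Br
Why: with one equivalent, electrophilic aromatic bromination stops at the more accessible C8 (between O1 and one benzyloxy group), leaving C6 as the only free carbon of ring A.

Step 6
Reactants: 6 3-O-acetyl-5,7,3',4'-tetra-O-benzyl-8-bromo-4β-(2-ethoxyethoxy)epicatechin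
Product: 7 3-O-acetyl-5,7,3',4'-tetra-O-benzyl-8-bromo-4β-(2,6-dimethylphenylthio)epicatechin
Conditions: 2,6-Me2C6H3SH (3 equiv), BF3·OEt2 (0.3 equiv), CH2Cl2, –78 → –30 °C
Reagents that add atoms: 2,6-dimethylbenzenethiol, Cc1cccc(C)c1S
Why: Lewis acid-mediated thiolysis (SN1 through the acetate-stabilised C4 cation) installs a soft leaving group trans to the 3-acetate, and the two ortho methyl groups shield sulfur against later thio-group transfer.

Step 7
Reactants: 5 3-O-acetyl-5,7,3',4'-tetra-O-benzyl-6,8-dibromo-4β-(2-ethoxyethoxy)epicatechin; 7 3-O-acetyl-5,7,3',4'-tetra-O-benzyl-8-bromo-4β-(2,6-dimethylphenylthio)epicatechin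
Product: 8 dimer thioether [unit 1 = 3-O-acetyl-tetra-O-benzyl-6,8-dibromoepicatechin; 4β→6; unit 2 = 3-O-acetyl-tetra-O-benzyl-8-bromo-4β-(2,6-dimethylphenylthio)epicatechin]
Conditions: 5 (1.2 equiv), BF3·OEt2 (0.5 equiv), CH2Cl2, –78 → –20 °C
Reagents that add atoms: none
Why: in this Friedel–Crafts alkylation the oxophilic boron ionises only the C4–O bond of 5, and the cation, covered on its α-face by the participating 3-acetate and the 2-aryl group, is taken on the β-face by C6 of 7, the only unsubstituted carbon of its ring A, which fixes the 4β→6 link.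

Step 8
Reactants: 9 3,5-dibenzyloxyphenol
Product: 10 (3,5-dibenzyloxyphenoxy)triisopropylsilane
Conditions: iPr3SiCl, imidazole, DMF, rt
Reagents that add atoms: triisopropylsilyl chloride, CC(C)[Si](Cl)(C(C)C)C(C)C
Why: silylation of the phenol gives a bulky ether that later shields both ring carbons next to it.

Step 9
Reactants: 4 3-O-acetyl-5,7,3',4'-tetra-O-benzyl-4β-(2-ethoxyethoxy)epicatechin; 10 (3,5-dibenzyloxyphenoxy)triisopropylsilane
Product: 11 3-O-acetyl-5,7,3',4'-tetra-O-benzyl-4β-[2,6-dibenzyloxy-4-(triisopropylsilyloxy)phenyl]epicatechin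
Conditions: 10 (4 equiv), TMSOTf (0.3 equiv), CH2Cl2, –78 °C; Et3N quench
Reagents that add atoms: none
Why: in this Friedel–Crafts alkylation the excess phloroglucinol triether outcompetes self-condensation of 4 and should be attacked between its two benzyloxy groups, because both carbons next to the triisopropylsilyloxy group are shielded, while the 3-acetate directs the new bond to the β-face (4β).

Step 10
Reactants: 8 dimer thioether; 11 3-O-acetyl-5,7,3',4'-tetra-O-benzyl-4β-[2,6-dibenzyloxy-4-(triisopropylsilyloxy)phenyl]epicatechin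
Product: 12 silyl-capped trimer [unit 1-(4β→6)-unit 2-(4β→8)-unit 3 carrying the 4β-(2,6-dibenzyloxy-4-triisopropylsilyloxyphenyl) cap]
Conditions: 11 (1.5 equiv), AgBF4 (1.5 equiv), 2,6-di-tert-butyl-4-methylpyridine (2 equiv), 4 Å MS, THF/CH2Cl2, –20 → 0 °C, dark
Reagents that add atoms: none
Why: the thiophilic silver salt ionises only the C4–S bond of unit 2 (ethers, esters and aryl bromides are inert), and the cation is captured on its β-face by C8 of unit 3, the most nucleophilic and least hindered ring A carbon of 11, in the usual 4β→8 sense.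

Step 11
Reactants: 12 silyl-capped trimer
Product: 13 phenol-capped trimer [cap = 2,6-dibenzyloxy-4-hydroxyphenyl]
Conditions: Bu4NF (1.2 equiv), AcOH (1.2 equiv), THF, 0 °C
Reagents that add atoms: none
Why: fluoride cleaves the aryl silyl ether, and the acetic acid buffer keeps the three acetates safe from the phenoxide.

Step 12
Reactants: 13 phenol-capped trimer
Product: 15 trimer salicyl alcohol [cap = 2,6-dibenzyloxy-4-hydroxy-3-(hydroxymethyl)phenyl], via 2-phenyl-4H-1,3,2-benzodioxaborin 14 (not isolated)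
Conditions: PhB(OH)2 (1.5 equiv), (CH2O)n, EtCO2H (cat.), toluene, 80 °C, 4 Å MS; then 30% H2O2, THF, 0 °C
Reagents that add atoms: paraformaldehyde (as formaldehyde), C=O; phenylboronic acid, OB(O)c1ccccc1 (its atoms remain only in 14)
Why: in this boronate-templated ortho-hydroxymethylation the phenol, boronic acid and formaldehyde condense to the cyclic boronate 14, so the new C–C bond can form only ortho to the single free phenol (both ortho carbons are equivalent and a second substitution is excluded once the oxygen is tied up), and oxidative cleavage of the B–C bond releases the diol.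

Step 13
Reactants: 16 3,4-dibenzyloxybenzaldehyde
Product: 17 1,2-dibenzyloxy-4-ethynylbenzene
Conditions: dimethyl (1-diazo-2-oxopropyl)phosphonate, K2CO3, MeOH/THF, rt
Reagents that add atoms: dimethyl (1-diazo-2-oxopropyl)phosphonate, CC(=O)C(=[N+]=[N-])P(=O)(OC)OC
Why: the Ohira–Bestmann homologation (Seyferth–Gilbert type) converts the aldehyde into the terminal alkyne under mild carbonate conditions.

Step 14
Reactants: 17 1,2-dibenzyloxy-4-ethynylbenzene
Product: 18 (Z)-2-(3,4-dibenzyloxyphenyl)vinyl acetate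
Conditions: AcOH (1.5 equiv), Ru(η3-CH2C(CH3)CH2)2(Ph2P(CH2)4PPh2) (2 mol %), toluene, 60 °C
Reagents that add atoms: acetic acid, CC(=O)O
Why: ruthenium-catalysed anti-Markovnikov hydro-acyloxylation of a terminal alkyne proceeds through a vinylidene and delivers the (Z)-enol ester.

Step 15
Reactants: 15 trimer salicyl alcohol; 18 (Z)-2-(3,4-dibenzyloxyphenyl)vinyl acetate
Product: 20 protected tetramer [hexadeca-O-benzyl tetra-O-acetyl tribromide; unit 4 closed as 3-O-acetyl-5,7,3',4'-tetra-O-benzylepicatechin bonded through C6], via ortho-quinone methide 19 (not isolated)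
Conditions: 18 (3 equiv), TRIP (10 mol %, the enantiomer found to give 2R,3R in unit 4), 5 Å MS, toluene, –20 → 0 °C
Reagents that add atoms: none
Why: Proposed new method: the phosphoric acid protonates the benzylic hydroxyl of 15, water leaves with help from the three ring oxygens, and the hydrogen-bonded ortho-quinone methide 19 is attacked at its CH2 by the acetoxy-bearing carbon of 18 while the methide oxygen closes onto the benzylic carbon in a concerted but asynchronous inverse-electron-demand hetero-(4+2) cycloaddition; the closest known reaction type is the chiral Brønsted acid-catalysed (4+2) cycloaddition of in situ generated ortho-quinone methides with styrenes and enol ethers, not yet shown for a β-acyloxystyrene on an unsubstituted methide of this kind. The one new ring, ring C of unit 4, closes in the (4+2) mode, C3–C4 forming ahead of O1–C2 within a single six-membered transition state. The cis C2-aryl/C3-acetoxy relationship follows from suprafacial addition to the Z-alkene, provided O1–C2 closure inside the contact ion pair is faster than rotation about C2–C3 or acetoxonium formation, and the absolute sense (2R,3R) is set by the chiral phosphate, which holds the methide by a hydrogen bond and shields one face of the approaching alkene, the trimer stereocentres being too remote to decide. Regiochemistry (aryl on C2, acetoxy on C3) rests on the para-benzyloxyaryl group stabilising positive charge better than the acetoxy group. The 4→6 attachment needs no control because 15 has one free phenol whose two ortho carbons are equivalent, and chemoselectivity is secured by the absence of any other free hydroxyl and by the mildness of the acid toward acetates, aryl bromides and interflavan bonds.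

Step 16
Reactants: 20 protected tetramer
Product: 21 hexadeca-O-benzyl tribromo tetramer tetraol
Conditions: NaOMe (0.4 equiv), MeOH/THF (1:1), rt
Reagents that add atoms: none
Why: methoxide-catalysed transesterification removes the four 3-acetates, and with every phenol benzylated there is no pathway for C2 epimerisation or interflavan cleavage.

Step 17
Reactants: 21 hexadeca-O-benzyl tribromo tetramer tetraol
Product: 22 epicatechin-(4β→6)-epicatechin-(4β→8)-epicatechin-(4β→6)-epicatechin (target)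
Conditions: H2 (1 atm), Pd(OH)2/C, Et3N (3.3 equiv), THF/MeOH/H2O, rt
Reagents that add atoms: none
Why: hydrogenolysis cleaves the sixteen benzyl ethers and hydrodehalogenates the three aryl bromides in one operation, with triethylamine taking up HBr so that the acid-labile interflavan bonds are not touched.

**Compound list**

1 | (–)-epicatechin, (2R,3R) | O[C@@H]1Cc2c(O)cc(O)cc2O[C@@H]1c1ccc(O)c(O)c1 | starting material

2 | 5,7,3',4'-tetra-O-benzyl-(–)-epicatechin | c9ccccc9COc1cc(OCc9ccccc9)c2c(c1)O[C@H](c8ccc(OCc9ccccc9)c(OCc9ccccc9)c8)[C@H](O)C2 | intermediate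

3 | 5,7,3',4'-tetra-O-benzyl-4β-(2-ethoxyethoxy)epicatechin (4-alkoxy trans to 3-OH) | c9ccccc9COc1cc(OCc9ccccc9)c2c(c1)O[C@H](c8ccc(OCc9ccccc9)c(OCc9ccccc9)c8)[C@H](O)[C@H]2OCCOCC | intermediate

4 | 3-O-acetyl-5,7,3',4'-tetra-O-benzyl-4β-(2-ethoxyethoxy)epicatechin | c9ccccc9COc1cc(OCc9ccccc9)c2c(c1)O[C@H](c8ccc(OCc9ccccc9)c(OCc9ccccc9)c8)[C@H](OC(C)=O)[C@H]2OCCOCC | intermediate

5 | 3-O-acetyl-5,7,3',4'-tetra-O-benzyl-6,8-dibromo-4β-(2-ethoxyethoxy)epicatechin | c9ccccc9COc1c(Br)c(OCc9ccccc9)c2c(c1Br)O[C@H](c8ccc(OCc9ccccc9)c(OCc9ccccc9)c8)[C@H](OC(C)=O)[C@H]2OCCOCC | intermediate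

6 | 3-O-acetyl-5,7,3',4'-tetra-O-benzyl-8-bromo-4β-(2-ethoxyethoxy)epicatechin | c9ccccc9COc1cc(OCc9ccccc9)c2c(c1Br)O[C@H](c8ccc(OCc9ccccc9)c(OCc9ccccc9)c8)[C@H](OC(C)=O)[C@H]2OCCOCC | intermediate

7 | 3-O-acetyl-5,7,3',4'-tetra-O-benzyl-8-bromo-4β-(2,6-dimethylphenylthio)epicatechin | c9ccccc9COc1cc(OCc9ccccc9)c2c(c1Br)O[C@H](c8ccc(OCc9ccccc9)c(OCc9ccccc9)c8)[C@H](OC(C)=O)[C@H]2Sc7c(C)cccc7C | intermediate

8 | dimer thioether: 3-O-acetyl-tetra-O-benzyl-6,8-dibromoepicatechin-(4β→6)-[3-O-acetyl-tetra-O-benzyl-8-bromo-4β-(2,6-dimethylphenylthio)epicatechin] | c9ccccc9COc1c(Br)c(OCc9ccccc9)c2c(c1Br)O[C@H](c8ccc(OCc9ccccc9)c(OCc9ccccc9)c8)[C@H](OC(C)=O)[C@H]2c1c(OCc9ccccc9)c(Br)c2c(c1OCc9ccccc9)[C@H](Sc7c(C)cccc7C)[C@@H](OC(C)=O)[C@@H](c8ccc(OCc9ccccc9)c(OCc9ccccc9)c8)O2 | intermediate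

9 | 3,5-dibenzyloxyphenol | Oc1cc(OCc2ccccc2)cc(OCc2ccccc2)c1 | starting material

10 | (3,5-dibenzyloxyphenoxy)triisopropylsilane | CC(C)[Si](C(C)C)(C(C)C)Oc1cc(OCc2ccccc2)cc(OCc2ccccc2)c1 | intermediate

11 | 3-O-acetyl-5,7,3',4'-tetra-O-benzyl-4β-[2,6-dibenzyloxy-4-(triisopropylsilyloxy)phenyl]epicatechin | c9ccccc9COc1cc(OCc9ccccc9)c2c(c1)O[C@H](c8ccc(OCc9ccccc9)c(OCc9ccccc9)c8)[C@H](OC(C)=O)[C@H]2c1c(OCc9ccccc9)cc(O[Si](C(C)C)(C(C)C)C(C)C)cc1OCc9ccccc9 | intermediate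

12 | silyl-capped trimer: unit 1 (6,8-dibromo)-(4β→6)-unit 2 (8-bromo)-(4β→8)-unit 3, each 3-O-acetyl and tetra-O-benzyl, unit 3 carrying 4β-[2,6-dibenzyloxy-4-(triisopropylsilyloxy)phenyl] | c9ccccc9COc1c(Br)c(OCc9ccccc9)c2c(c1Br)O[C@H](c8ccc(OCc9ccccc9)c(OCc9ccccc9)c8)[C@H](OC(C)=O)[C@H]2c1c(OCc9ccccc9)c(Br)c2c(c1OCc9ccccc9)[C@H](c1c(OCc9ccccc9)cc(OCc9ccccc9)c3c1O[C@H](c8ccc(OCc9ccccc9)c(OCc9ccccc9)c8)[C@H](OC(C)=O)[C@H]3c1c(OCc9ccccc9)cc(O[Si](C(C)C)(C(C)C)C(C)C)cc1OCc9ccccc9)[C@@H](OC(C)=O)[C@@H](c8ccc(OCc9ccccc9)c(OCc9ccccc9)c8)O2 | intermediate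

13 | phenol-capped trimer: as 12 with the cap 2,6-dibenzyloxy-4-hydroxyphenyl | c9ccccc9COc1c(Br)c(OCc9ccccc9)c2c(c1Br)O[C@H](c8ccc(OCc9ccccc9)c(OCc9ccccc9)c8)[C@H](OC(C)=O)[C@H]2c1c(OCc9ccccc9)c(Br)c2c(c1OCc9ccccc9)[C@H](c1c(OCc9ccccc9)cc(OCc9ccccc9)c3c1O[C@H](c8ccc(OCc9ccccc9)c(OCc9ccccc9)c8)[C@H](OC(C)=O)[C@H]3c1c(OCc9ccccc9)cc(O)cc1OCc9ccccc9)[C@@H](OC(C)=O)[C@@H](c8ccc(OCc9ccccc9)c(OCc9ccccc9)c8)O2 | intermediate

14 | trimer 2-phenyl-4H-1,3,2-benzodioxaborin: cap phenol oxygen and new ortho CH2O bridged by B–Ph | c9ccccc9COc1c(Br)c(OCc9ccccc9)c2c(c1Br)O[C@H](c8ccc(OCc9ccccc9)c(OCc9ccccc9)c8)[C@H](OC(C)=O)[C@H]2c1c(OCc9ccccc9)c(Br)c2c(c1OCc9ccccc9)[C@H](c1c(OCc9ccccc9)cc(OCc9ccccc9)c3c1O[C@H](c8ccc(OCc9ccccc9)c(OCc9ccccc9)c8)[C@H](OC(C)=O)[C@H]3c1c(OCc9ccccc9)cc4OB(c7ccccc7)OCc4c1OCc9ccccc9)[C@@H](OC(C)=O)[C@@H](c8ccc(OCc9ccccc9)c(OCc9ccccc9)c8)O2 | intermediate (not isolated)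

15 | trimer salicyl alcohol: as 13 with the cap 2,6-dibenzyloxy-4-hydroxy-3-(hydroxymethyl)phenyl | c9ccccc9COc1c(Br)c(OCc9ccccc9)c2c(c1Br)O[C@H](c8ccc(OCc9ccccc9)c(OCc9ccccc9)c8)[C@H](OC(C)=O)[C@H]2c1c(OCc9ccccc9)c(Br)c2c(c1OCc9ccccc9)[C@H](c1c(OCc9ccccc9)cc(OCc9ccccc9)c3c1O[C@H](c8ccc(OCc9ccccc9)c(OCc9ccccc9)c8)[C@H](OC(C)=O)[C@H]3c1c(OCc9ccccc9)cc(O)c(CO)c1OCc9ccccc9)[C@@H](OC(C)=O)[C@@H](c8ccc(OCc9ccccc9)c(OCc9ccccc9)c8)O2 | intermediate

16 | 3,4-dibenzyloxybenzaldehyde | O=Cc1ccc(OCc2ccccc2)c(OCc2ccccc2)c1 | starting material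

17 | 1,2-dibenzyloxy-4-ethynylbenzene | C#Cc1ccc(OCc2ccccc2)c(OCc2ccccc2)c1 | intermediate

18 | (Z)-2-(3,4-dibenzyloxyphenyl)vinyl acetate | CC(=O)O/C=C\c1ccc(OCc2ccccc2)c(OCc2ccccc2)c1 | intermediate

19 | trimer ortho-quinone methide: cap as 3,5-dibenzyloxy-6-methylenecyclohexa-2,4-dienone bonded through C4 | c9ccccc9COc1c(Br)c(OCc9ccccc9)c2c(c1Br)O[C@H](c8ccc(OCc9ccccc9)c(OCc9ccccc9)c8)[C@H](OC(C)=O)[C@H]2c1c(OCc9ccccc9)c(Br)c2c(c1OCc9ccccc9)[C@H](c1c(OCc9ccccc9)cc(OCc9ccccc9)c3c1O[C@H](c8ccc(OCc9ccccc9)c(OCc9ccccc9)c8)[C@H](OC(C)=O)[C@H]3C1=C(OCc9ccccc9)C(=C)C(=O)C=C1OCc9ccccc9)[C@@H](OC(C)=O)[C@@H](c8ccc(OCc9ccccc9)c(OCc9ccccc9)c8)O2 | intermediate (not isolated)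

20 | protected tetramer: unit 1 (6,8-dibromo)-(4β→6)-unit 2 (8-bromo)-(4β→8)-unit 3-(4β→6)-unit 4, every unit 3-O-acetyl-5,7,3',4'-tetra-O-benzylepicatechin | c9ccccc9COc1c(Br)c(OCc9ccccc9)c2c(c1Br)O[C@H](c8ccc(OCc9ccccc9)c(OCc9ccccc9)c8)[C@H](OC(C)=O)[C@H]2c1c(OCc9ccccc9)c(Br)c2c(c1OCc9ccccc9)[C@H](c1c(OCc9ccccc9)cc(OCc9ccccc9)c3c1O[C@H](c8ccc(OCc9ccccc9)c(OCc9ccccc9)c8)[C@H](OC(C)=O)[C@H]3c1c(OCc9ccccc9)cc3c(c1OCc9ccccc9)C[C@@H](OC(C)=O)[C@@H](c8ccc(OCc9ccccc9)c(OCc9ccccc9)c8)O3)[C@@H](OC(C)=O)[C@@H](c8ccc(OCc9ccccc9)c(OCc9ccccc9)c8)O2 | intermediate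

21 | hexadeca-O-benzyl tribromo tetramer tetraol: as 20 with four free 3-hydroxyls | c9ccccc9COc1c(Br)c(OCc9ccccc9)c2c(c1Br)O[C@H](c8ccc(OCc9ccccc9)c(OCc9ccccc9)c8)[C@H](O)[C@H]2c1c(OCc9ccccc9)c(Br)c2c(c1OCc9ccccc9)[C@H](c1c(OCc9ccccc9)cc(OCc9ccccc9)c3c1O[C@H](c8ccc(OCc9ccccc9)c(OCc9ccccc9)c8)[C@H](O)[C@H]3c1c(OCc9ccccc9)cc3c(c1OCc9ccccc9)C[C@@H](O)[C@@H](c8ccc(OCc9ccccc9)c(OCc9ccccc9)c8)O3)[C@@H](O)[C@@H](c8ccc(OCc9ccccc9)c(OCc9ccccc9)c8)O2 | intermediate

22 | epicatechin-(4β→6)-epicatechin-(4β→8)-epicatechin-(4β→6)-epicatechin | Oc1cc(O)c2c(c1)O[C@H](c1ccc(O)c(O)c1)[C@H](O)[C@H]2c1c(O)cc2c(c1O)[C@H](c1c(O)cc(O)c3c1O[C@H](c1ccc(O)c(O)c1)[C@H](O)[C@H]3c1c(O)cc3c(c1O)C[C@@H](O)[C@@H](c1ccc(O)c(O)c1)O3)[C@@H](O)[C@@H](c1ccc(O)c(O)c1)O2 | target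

**Step count**

Total: 17 steps. Longest linear sequence: 12 steps (steps 1, 2, 3, 5, 6, 7, 10, 11, 12, 15, 16, 17).

**Steps most likely to fail**

1. Step 15. The annulation may lose the alkene geometry through a stepwise cationic pathway (bond rotation or acetoxonium formation before O1–C2 closure), may show weak facial discrimination by the acid, may divert into acetyl transfer from the enol ester to the salicyl alcohol, or the methide may condense with itself. The fallback uses known interflavan chemistry, sets out from 8 and 4 and comes back at 22. Activation of 8 with AgBF4 and 2,6-di-tert-butyl-4-methylpyridine in the presence of an excess of 4, whose C8 is the nucleophile and whose 4-(2-ethoxyethoxy) group is inert to the silver salt, should give the trimer 4β-(2-ethoxyethoxy) ether F1. Bromination of 2 with one equivalent of NBS gives 8-bromo-5,7,3',4'-tetra-O-benzylepicatechin F2, whose only free ring A carbon (C6) is alkylated by F1 under catalytic TMSOTf to give the 4β→6-linked tetrabromo tetramer triacetate F3. NaOMe in MeOH/THF then gives the tetrabromo tetramer tetraol F4, and hydrogenolysis over Pd(OH)2/C with Et3N removes four bromines and sixteen benzyl groups to reach 22.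

2. Step 7. Carbon–carbon bond formation at the bromine-deactivated and doubly flanked C6 of 7 may be slow, so that proton loss from the cation of 5 to the flav-3-ene or premature loss of the arylthio group takes over. The fallback introduces the leaving group of unit 2 after the coupling; it sets out from 2 and 5 and comes back at 12. Acetylation of 2 gives 3-O-acetyl-5,7,3',4'-tetra-O-benzylepicatechin F5, and NBS (1 equiv) gives its 8-bromide F6, which has no C4 substituent. TMSOTf-mediated coupling with 5 gives the 4β→6 dimer F7. DDQ with 2-ethoxyethanol then oxidises the only unhindered benzylic methylene (C4 of unit 2) to the dimer 4β-(2-ethoxyethoxy) ether F8, which is coupled with 11 under catalytic TMSOTf to give 12.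

3. Step 9. The cation may alkylate a ring carbon next to the silyl ether instead of the carbon between the two benzyl ethers, and chain growth through C8 of the product may compete. The fallback makes the regiochemistry unambiguous by symmetry; it sets out from 4 and comes back at 11. Capture of the cation from 4 by an excess of free phloroglucinol (TMSOTf, THF/CH2Cl2) gives 3-O-acetyl-5,7,3',4'-tetra-O-benzyl-4β-(2,4,6-trihydroxyphenyl)epicatechin F9. The unhindered hydroxyl para to the flavanyl group is silylated selectively (iPr3SiCl, imidazole) to the 4-silyl ether F10, and the two flanking hydroxyls are benzylated (BnBr, K2CO3, acetone) to give 11.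

**Further compounds**

F1 | step 15 | trimer 4β-(2-ethoxyethoxy) ether: unit 1 (6,8-dibromo)-(4β→6)-unit 2 (8-bromo)-(4β→8)-unit 3 with 4β-OCH2CH2OEt, all 3-O-acetyl tetra-O-benzyl | c9ccccc9COc1c(Br)c(OCc9ccccc9)c2c(c1Br)O[C@H](c8ccc(OCc9ccccc9)c(OCc9ccccc9)c8)[C@H](OC(C)=O)[C@H]2c1c(OCc9ccccc9)c(Br)c2c(c1OCc9ccccc9)[C@H](c1c(OCc9ccccc9)cc(OCc9ccccc9)c3c1O[C@H](c8ccc(OCc9ccccc9)c(OCc9ccccc9)c8)[C@H](OC(C)=O)[C@H]3OCCOCC)[C@@H](OC(C)=O)[C@@H](c8ccc(OCc9ccccc9)c(OCc9ccccc9)c8)O2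

F2 | step 15 | 8-bromo-5,7,3',4'-tetra-O-benzylepicatechin | c9ccccc9COc1cc(OCc9ccccc9)c2c(c1Br)O[C@H](c8ccc(OCc9ccccc9)c(OCc9ccccc9)c8)[C@H](O)C2

F3 | step 15 | tetrabromo tetramer triacetate: as 20 but unit 4 is 8-bromo with free 3-hydroxyl | c9ccccc9COc1c(Br)c(OCc9ccccc9)c2c(c1Br)O[C@H](c8ccc(OCc9ccccc9)c(OCc9ccccc9)c8)[C@H](OC(C)=O)[C@H]2c1c(OCc9ccccc9)c(Br)c2c(c1OCc9ccccc9)[C@H](c1c(OCc9ccccc9)cc(OCc9ccccc9)c3c1O[C@H](c8ccc(OCc9ccccc9)c(OCc9ccccc9)c8)[C@H](OC(C)=O)[C@H]3c1c(OCc9ccccc9)c(Br)c3c(c1OCc9ccccc9)C[C@@H](O)[C@@H](c8ccc(OCc9ccccc9)c(OCc9ccccc9)c8)O3)[C@@H](OC(C)=O)[C@@H](c8ccc(OCc9ccccc9)c(OCc9ccccc9)c8)O2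

F4 | step 15 | tetrabromo tetramer tetraol: hexadeca-O-benzyl with four free 3-hydroxyls | c9ccccc9COc1c(Br)c(OCc9ccccc9)c2c(c1Br)O[C@H](c8ccc(OCc9ccccc9)c(OCc9ccccc9)c8)[C@H](O)[C@H]2c1c(OCc9ccccc9)c(Br)c2c(c1OCc9ccccc9)[C@H](c1c(OCc9ccccc9)cc(OCc9ccccc9)c3c1O[C@H](c8ccc(OCc9ccccc9)c(OCc9ccccc9)c8)[C@H](O)[C@H]3c1c(OCc9ccccc9)c(Br)c3c(c1OCc9ccccc9)C[C@@H](O)[C@@H](c8ccc(OCc9ccccc9)c(OCc9ccccc9)c8)O3)[C@@H](O)[C@@H](c8ccc(OCc9ccccc9)c(OCc9ccccc9)c8)O2

F5 | step 7 | 3-O-acetyl-5,7,3',4'-tetra-O-benzylepicatechin | c9ccccc9COc1cc(OCc9ccccc9)c2c(c1)O[C@H](c8ccc(OCc9ccccc9)c(OCc9ccccc9)c8)[C@H](OC(C)=O)C2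

F6 | step 7 | 3-O-acetyl-5,7,3',4'-tetra-O-benzyl-8-bromoepicatechin | c9ccccc9COc1cc(OCc9ccccc9)c2c(c1Br)O[C@H](c8ccc(OCc9ccccc9)c(OCc9ccccc9)c8)[C@H](OC(C)=O)C2

F7 | step 7 | dimer: 3-O-acetyl-tetra-O-benzyl-6,8-dibromoepicatechin-(4β→6)-(3-O-acetyl-tetra-O-benzyl-8-bromoepicatechin) | c9ccccc9COc1c(Br)c(OCc9ccccc9)c2c(c1Br)O[C@H](c8ccc(OCc9ccccc9)c(OCc9ccccc9)c8)[C@H](OC(C)=O)[C@H]2c1c(OCc9ccccc9)c(Br)c2c(c1OCc9ccccc9)C[C@@H](OC(C)=O)[C@@H](c8ccc(OCc9ccccc9)c(OCc9ccccc9)c8)O2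

F8 | step 7 | dimer 4β-(2-ethoxyethoxy) ether: as F7 with 4β-OCH2CH2OEt on unit 2 | c9ccccc9COc1c(Br)c(OCc9ccccc9)c2c(c1Br)O[C@H](c8ccc(OCc9ccccc9)c(OCc9ccccc9)c8)[C@H](OC(C)=O)[C@H]2c1c(OCc9ccccc9)c(Br)c2c(c1OCc9ccccc9)[C@H](OCCOCC)[C@@H](OC(C)=O)[C@@H](c8ccc(OCc9ccccc9)c(OCc9ccccc9)c8)O2

F9 | step 9 | 3-O-acetyl-5,7,3',4'-tetra-O-benzyl-4β-(2,4,6-trihydroxyphenyl)epicatechin | c9ccccc9COc1cc(OCc9ccccc9)c2c(c1)O[C@H](c8ccc(OCc9ccccc9)c(OCc9ccccc9)c8)[C@H](OC(C)=O)[C@H]2c1c(O)cc(O)cc1O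

F10 | step 9 | 3-O-acetyl-5,7,3',4'-tetra-O-benzyl-4β-[2,6-dihydroxy-4-(triisopropylsilyloxy)phenyl]epicatechin | c9ccccc9COc1cc(OCc9ccccc9)c2c(c1)O[C@H](c8ccc(OCc9ccccc9)c(OCc9ccccc9)c8)[C@H](OC(C)=O)[C@H]2c1c(O)cc(O[Si](C(C)C)(C(C)C)C(C)C)cc1O
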